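## The problem

The target 21 is a 19-membered macrocycle built from four benzene rings joined alternately by two diaryl ether oxygens and two CH2CH2 bridges. Going round the ring: catechol ring A (a 5-alkyl-3-aryloxybenzene-1,2-diol), O, para-phenylene ring B, CH2CH2, catechol ring C (same pattern as ring A), O, meta-phenylene ring D, CH2CH2, back to ring A. There is no stereocentre, so the task is one of connectivity and ring formation only. Each ether oxygen sits on a catechol carbon next to another oxygenated carbon, so each diaryl ether amounts to O-arylation of a hindered, electron-rich phenol, and one of the four inter-ring links has to be closed as a macrocycle. The four catechol hydroxyls are easily oxidised to o-quinones and must stay masked until the last step, with masks that come off without cleaving the diaryl ethers. A ring D aryl bromide and a ring C silyl ether also have to survive ylides, an organotitanium reagent, heat, DDQ and acid. The enabling feature is ring B: it carries only the ether oxygen at C1 and the two-carbon bridge at C4, with four unsubstituted CH positions. That is the pattern delivered by a 2-oxygenated buta-1,3-diene (supplying C1, C2, C6 and C5) and a terminal acetylenic ketone (supplying C3 and C4, with the acyl carbon becoming the benzylic CH2 of the bridge) after cycloaddition and dehydrogenation. Because the diene oxygen can be attached to ring A by acylation and carbonyl methylenation, the A–O–B ether need not be made by arylation at all.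

## Retrosynthesis

**21 ⇒ 20 (four O–CH3 bonds).** The catechols are unmasked last. Methyl ethers are chosen because they are already present in the commercial aldehyde 3 and because BBr3 cleaves aryl methyl ethers while leaving diaryl ethers intact. Benzyl ethers would need hydrogenolysis, which is incompatible with the ring D bromide carried up to the macrocyclisation. Compound 20 has no free hydroxyl and is robust.

**20 ⇒ 19 (ring C oxygen to ring D carbon).** The macrocycle is opened at the C–O–D ether. This cut lets ring D enter as a plain 3-bromophenyl group from commercial 1 and keeps the key step intermolecular. Closing at a CH2CH2 bridge by intramolecular olefination would need two differentiated benzylic functions and an extra alkene reduction. The forward reaction is an intramolecular Ullmann etherification of a hindered phenol with an unactivated aryl bromide at high dilution, so 19 must carry no base-sensitive group.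

**19 ⇒ 18 ⇒ 17 (Si–O bond; benzylic CH2 from C=O).** The phenol is released from a triisopropylsilyl ether, chosen because it tolerates ylides, a Grignard reagent, oxidation, heat and DDQ and is removed by fluoride without touching the methyl ethers. The benzylic CH2 of the B–C bridge comes from the aryl ketone of 17 by ionic hydrogenation. The ketone is only there to activate the cycloaddition and is deleted before the basic macrocyclisation.

**17 ⇒ 9 + 15 (ring B bonds C2–C3 and C4–C5).** Ring B is taken apart into the 2-aryloxybuta-1,3-diene 9 and the ethynyl ketone 15; the forward reaction passes through the cyclohexa-1,4-diene 16.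
- Against cutting the A–O–B bond: that would require metal-mediated arylation of the hindered phenol 6 in the presence of its own ring D bromide.
- Against cutting the ring B–carbonyl bond: Friedel–Crafts acylation of a preformed diaryl ether would attack the more electron-rich ring A.
- Gain: 17, with four rings, splits into two fragments of similar size, both traceable to aldehyde 3.
- Demands on the forward step: para orientation, survival of the acid-labile diene and the base-labile ynone, and dehydrogenation before the enol ether of 16 can hydrolyse.

**9 ⇒ 8 ⇒ 6 + 7 (enol ether C=CH2; ester C–O).** The dienyl ether is the methylenation product of the aryl acrylate 8, which is the ester of phenol 6 and acryloyl chloride 7. The ring A oxygen is therefore acylated, which a hindered phenol accepts readily.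

**6 ⇒ 5 ⇒ 2 + 3; 2 ⇒ 1 (C=C of the D–A bridge).** The bibenzyl is the reduced form of stilbene 5, made by Wittig olefination of aldehyde 3 with the ylide 4 of phosphonium salt 2, itself from 3-bromobenzyl bromide 1. Olefination avoids organometallic chemistry on a substrate with an aryl bromide, and diimide reduces the alkene without touching C–Br, which H2 over Pd/C would not guarantee.

**15 ⇒ 14 ⇒ 12 + 13; 12 ⇒ 10 ⇒ 3 (carbinol–alkyne C–C; one-carbon homologation; Si–O).** The ynone is the oxidation product of propargylic alcohol 14, from ethynylmagnesium bromide 13 and arylacetaldehyde 12. Aldehyde 12 is the one-carbon homologue (through enol ether 11) of the silylated aldehyde 10, which is 3 with its phenol protected.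

## Roads not taken

**Alternative 1:** The cut is the ring B carbon to ring A oxygen bond, made last by ring contraction. A 20-membered macrolactone A1 (the ring A phenol esterified by a ring B benzoic acid) would be treated with Ni(cod)2, a chelating bis(dicyclohexylphosphino) ligand and K3PO4. Decarbonylation would then give the 19-membered tetra-O-methyl macrocycle A2, which has the structure of 20.
- Merits: all four rings are bought; the hindered ring A phenol is acylated, as in the chosen plan; the ring is closed by macrolactonisation, which is more dependable than a macrocyclic Ullmann coupling. In that respect this road is better.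
- Weak points: decarbonylative etherification needs oxidative addition of zerovalent nickel into the C(acyl)–O bond, which is easiest for electron-poor or heteroaromatic acyl groups and electron-poor aryloxides. A1 offers a 4-alkylbenzoyl group and an electron-rich, ortho-substituted aryloxide. The reductive elimination must also occur inside a contracting macrocycle at high temperature, with the released carbon monoxide competing for the metal.
- Comparison: the chosen plan sets against the easier ring closure a key step that is intermolecular, thermal, metal-free and of a well-known reaction class. It accepts the Ullmann closure as its own risk.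

**Alternative 2:** The cut is through ring D, which would be built by cycloaddition. The 4-aryloxy-6-(2-arylethyl)-2-pyrone A4, assembled from triacetic acid lactone A3 by substitution at C4 and chain extension at the 6-methyl group, would add phenyl vinyl sulfoxide A5 across C3 and C6. Decarboxylative cycloreversion and sulfoxide elimination would then give the open-chain tetra-aryl ester A6.
- Merits: A3 is cheap; the meta relationship of ring D follows from the 4,6-substitution of the pyrone with no regiochemical question, which is better than relying on an orientation rule; the hindered C–O–D ether is made by addition–elimination on a pyrone.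
- Weak points: 2-pyrones are sluggish dienes and A5 is a modest, thermally fragile dienophile, so forcing conditions are expected. A6 still lacks the B–C bridge: the ester carbon has to be reduced, one more carbon added, and the macrocycle closed onto the ring B bromide. The hindered A–O–B ether must also still be made by arylation.
- Comparison: the chosen plan sets against the safer regiochemistry a more reactive diene–dienophile pair. Its cycloaddition product 17 already holds every carbon of the target, so the endgame is only functional-group removal and one ring closure.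

**Alternative 3:** The cut is through ring A, which would be built by benzannulation. Irradiation of the diazo enone A7 with di-tert-butoxyethyne A8 would trigger photochemical Wolff rearrangement, ketene–alkyne (2+2) cycloaddition, four-electron ring opening and six-electron ring closure. The product is 5-[2-(3-bromophenyl)ethyl]-2,3-di-tert-butoxyphenol A9.
- Merits: the regiochemistry is fixed by the mechanism; the free phenol is differentiated from two acid-labile tert-butyl ethers, so ring A could later be unmasked more gently than with BBr3. In that respect this road is better.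
- Weak points: A9 is only an analogue of 6, which the chosen route reaches in three steps from commercial 3. A7 needs diazo chemistry and A8 is a labile alkyne that must be prepared. UV light can homolyse the aryl C–Br bond. Neither the hindered arylation nor the macrocycle is addressed, and tert-butyl aryl ethers would not survive the acidic ketone reduction that any later use of the ring B cycloaddition would need.
- Comparison: the chosen plan sets against the milder deprotection a purchased ring A and a key step that also solves the A–O–B ether, at the price of a final BBr3 demethylation.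

Key step: step 10

## Route

Assumption: the target has no stereocentre and is treated as conformationally mobile; alkenes 5 and 11 are carried as E/Z mixtures and alcohol 14 as a racemate because each element is removed in the next operation.

Step 1
Reactants: 1 3-bromobenzyl bromide
Product: 2 (3-bromobenzyl)triphenylphosphonium bromide
Conditions: PPh3, toluene, reflux
Reagents that add atoms: triphenylphosphine, c1ccc(cc1)P(c1ccccc1)c1ccccc1
Why: SN2 quaternisation of the phosphine by the benzylic bromide; the aryl bromide does not react with PPh3 without a catalyst, and the salt should crystallise from toluene.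

Step 2
Reactants: 2 (3-bromobenzyl)triphenylphosphonium bromide; 3 3-hydroxy-4,5-dimethoxybenzaldehyde
Product: 5 5-[2-(3-bromophenyl)ethenyl]-2,3-dimethoxyphenol (E/Z mixture), via phosphorus ylide 4 (not isolated)
Conditions: KOtBu (2.3 equiv), THF, 0 °C to rt; then 1 M aq HCl
Reagents that add atoms: none
Why: Wittig olefination with a semi-stabilised benzylic ylide; the extra base only turns the phenol into a phenoxide that is meta to the aldehyde and cannot deactivate it by conjugation. The alkene geometry is irrelevant because the double bond is reduced next.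

Step 3
Reactants: 5 5-[2-(3-bromophenyl)ethenyl]-2,3-dimethoxyphenol (E/Z mixture)
Product: 6 5-[2-(3-bromophenyl)ethyl]-2,3-dimethoxyphenol
Conditions: TsNHNH2, NaOAc, THF/H2O, reflux
Reagents that add atoms: none
Why: Diimide reduction; diimide released from the sulfonyl hydrazide transfers two hydrogens to the C=C bond through a concerted cyclic transition state and cannot cleave the aryl C–Br bond.

Step 4
Reactants: 6 5-[2-(3-bromophenyl)ethyl]-2,3-dimethoxyphenol; 7 acryloyl chloride
Product: 8 5-[2-(3-bromophenyl)ethyl]-2,3-dimethoxyphenyl prop-2-enoate
Conditions: Et3N, BHT (trace), CH2Cl2, 0 °C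
Reagents that add atoms: none
Why: O-acylation of a phenol by an acid chloride with an amine base, which a hindered phenol accepts readily; low temperature and a radical inhibitor suppress polymerisation and conjugate addition.

Step 5
Reactants: 8 5-[2-(3-bromophenyl)ethyl]-2,3-dimethoxyphenyl prop-2-enoate
Product: 9 5-[2-(3-bromophenyl)ethyl]-1-(buta-1,3-dien-2-yloxy)-2,3-dimethoxybenzene
Conditions: Cp2Ti(CH2)(Cl)AlMe2, pyridine (cat.), THF/toluene, −40 °C to rt; aq NaOH quench; filtration through basic alumina
Reagents that add atoms: Tebbe reagent Cp2Ti(CH2)(Cl)AlMe2, C[Al-]1(C)C[Ti]([Cl+]1)(C1C=CC=C1)C1C=CC=C1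
Why: Tebbe methylenation of an ester; Cp2Ti=CH2 adds across the ester C=O and the oxatitanacyclobutane collapses to the enol ether, driven by the Ti–O bond. Aryl esters and conjugated esters are established substrates, and the non-acidic, low-temperature conditions and basic work-up protect the acid-labile dienyl ether.

Step 6
Reactants: 3 3-hydroxy-4,5-dimethoxybenzaldehyde
Product: 10 3,4-dimethoxy-5-(triisopropylsilyloxy)benzaldehyde
Conditions: TIPSCl, imidazole, DMF, rt
Reagents that add atoms: triisopropylsilyl chloride, CC(C)[Si](Cl)(C(C)C)C(C)C
Why: Silylation of a phenol; the bulky silyl ether is chosen to survive the ylide, the Grignard reagent, dilute acid, heat and DDQ and to be removed later by fluoride.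

Step 7
Reactants: 10 3,4-dimethoxy-5-(triisopropylsilyloxy)benzaldehyde
Product: 12 2-[3,4-dimethoxy-5-(triisopropylsilyloxy)phenyl]acetaldehyde, via methyl enol ether 11 (not isolated)
Conditions: Ph3P(CH2OMe)Cl, KN(SiMe3)2, THF, 0 °C to rt; then 2 M aq HCl, THF, 40 °C
Reagents that add atoms: (methoxymethyl)triphenylphosphonium chloride, COC[P+](c1ccccc1)(c1ccccc1)c1ccccc1.[Cl-]; water, O
Why: Wittig methoxymethylenation followed by acid hydrolysis of the enol ether, a standard one-carbon homologation of an aryl aldehyde; the aryl triisopropylsilyl ether tolerates dilute aqueous acid.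

Step 8
Reactants: 12 2-[3,4-dimethoxy-5-(triisopropylsilyloxy)phenyl]acetaldehyde; 13 ethynylmagnesium bromide
Product: 14 1-[3,4-dimethoxy-5-(triisopropylsilyloxy)phenyl]but-3-yn-2-ol (racemic)
Conditions: THF, −78 °C to 0 °C; aq NH4Cl
Reagents that add atoms: none
Why: 1,2-Addition of an alkynyl Grignard reagent to an aldehyde; low temperature favours addition over enolisation of the arylacetaldehyde. The carbinol centre forms as a racemate and is erased in step 9.

Step 9
Reactants: 14 1-[3,4-dimethoxy-5-(triisopropylsilyloxy)phenyl]but-3-yn-2-ol (racemic)
Product: 15 1-[3,4-dimethoxy-5-(triisopropylsilyloxy)phenyl]but-3-yn-2-one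
Conditions: Dess–Martin periodinane, CH2Cl2, 0 °C to rt
Reagents that add atoms: none
Why: Dess–Martin oxidation of a secondary propargylic alcohol to the ynone; the neutral, non-basic conditions should leave the acidic benzylic CH2 and the terminal alkyne undisturbed. The ynone is used promptly.

Step 10
Reactants: 9 5-[2-(3-bromophenyl)ethyl]-1-(buta-1,3-dien-2-yloxy)-2,3-dimethoxybenzene; 15 1-[3,4-dimethoxy-5-(triisopropylsilyloxy)phenyl]but-3-yn-2-one
Product: 17 1-(4-{5-[2-(3-bromophenyl)ethyl]-2,3-dimethoxyphenoxy}phenyl)-2-[3,4-dimethoxy-5-(triisopropylsilyloxy)phenyl]ethan-1-one, via cyclohexa-1,4-diene adduct 16 (not isolated)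
Conditions: 15 (1.3 equiv), BHT (cat.), toluene, 100 °C, sealed tube; then DDQ (1.1 equiv), 0 °C to rt
Reagents that add atoms: none
Why: A thermal, concerted but asynchronous (4+2) cycloaddition of the s-cis diene 9 (HOMO) with the ynone 15 (LUMO) gives the cyclohexa-1,4-diene 16. DDQ then abstracts hydride from a doubly allylic CH2 to give a cation stabilised by the enol ether oxygen, and loss of a proton aromatises the ring. The closest known reaction type is the Diels–Alder reaction of 2-alkoxy- and 2-silyloxybuta-1,3-dienes with acetylenic ketones and esters followed by dehydrogenation to para-substituted aryl ethers. Ring B is closed by an intermolecular two-bond annulation (C2–C3 and C4–C5 of ring B) and then made aromatic by loss of two hydrogens. No stereocentre is formed, since the two sp3 carbons of 16 are CH2 groups. The step needs para orientation: the oxygen on C2 of the diene puts the largest HOMO coefficient on C1, which bonds to the unsubstituted alkyne carbon carrying the largest LUMO coefficient, so the acyl-bearing carbon ends up 1,4 to the oxygen-bearing carbon. It also needs chemoselective oxidation: dehydrogenation of a 1,4-cyclohexadiene is far faster than attack of DDQ on the benzylic CH2 groups, so about one equivalent at or below room temperature should suffice. Working in one flask keeps the enol ether of 16 from hydrolysing before it is aromatised.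

Step 11
Reactants: 17 1-(4-{5-[2-(3-bromophenyl)ethyl]-2,3-dimethoxyphenoxy}phenyl)-2-[3,4-dimethoxy-5-(triisopropylsilyloxy)phenyl]ethan-1-one
Product: 18 {5-[2-(4-{5-[2-(3-bromophenyl)ethyl]-2,3-dimethoxyphenoxy}phenyl)ethyl]-2,3-dimethoxyphenoxy}triisopropylsilane
Conditions: Et3SiH (4 equiv), CF3CO2H, CH2Cl2, 0 °C to rt
Reagents that add atoms: none
Why: Ionic hydrogenation of an aryl ketone to the methylene; the protonated ketone takes hydride from the silane, the benzylic alcohol ionises to a cation stabilised by the para aryloxy group, and a second hydride transfer completes the reduction. The aryl bromide and the ethers are inert.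

Step 12
Reactants: 18 {5-[2-(4-{5-[2-(3-bromophenyl)ethyl]-2,3-dimethoxyphenoxy}phenyl)ethyl]-2,3-dimethoxyphenoxy}triisopropylsilane
Product: 19 5-[2-(4-{5-[2-(3-bromophenyl)ethyl]-2,3-dimethoxyphenoxy}phenyl)ethyl]-2,3-dimethoxyphenol
Conditions: Bu4NF, THF, 0 °C; aq NH4Cl
Reagents that add atoms: none
Why: Fluoride-induced cleavage of the aryl silyl ether, driven by the Si–F bond; methyl ethers, diaryl ether and aryl bromide are untouched.

Step 13
Reactants: 19 5-[2-(4-{5-[2-(3-bromophenyl)ethyl]-2,3-dimethoxyphenoxy}phenyl)ethyl]-2,3-dimethoxyphenol
Product: 20 tetra-O-methyl 19-membered macrocycle (rings A to D, ring C oxygen bonded to ring D)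
Conditions: CuI (30 mol %), N,N-dimethylglycine hydrochloride (60 mol %), Cs2CO3, 1,4-dioxane, 100 °C, slow addition of 19 to about 2 mM
Reagents that add atoms: none
Why: Intramolecular Ullmann diaryl ether synthesis catalysed by monovalent copper with an amino acid ligand, a combination that tolerates ortho-alkoxy phenols and unactivated aryl bromides; high dilution favours closure of the 19-membered ring over oligomerisation. The substrate no longer has a base-sensitive group.

Step 14
Reactants: 20 tetra-O-methyl 19-membered macrocycle
Product: 21 CNP0511668.0 (19-membered macrocyclic tetraphenol with catechol rings A and C)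
Conditions: BBr3 (excess), CH2Cl2, −78 °C to rt; then H2O, under argon
Reagents that add atoms: none
Why: Lewis acid demethylation; BBr3 coordinates each methoxy oxygen and bromide attacks the methyl carbon (SN2). The diaryl ether oxygens carry no sp3 carbon and survive, as is usual for macrocyclic bis(bibenzyl) ethers.

## Compound list

1 | 3-bromobenzyl bromide | BrCc1cccc(Br)c1 | starting material
2 | (3-bromobenzyl)triphenylphosphonium bromide | Brc1cccc(C[P+](c2ccccc2)(c2ccccc2)c2ccccc2)c1.[Br-] | intermediate
3 | 3-hydroxy-4,5-dimethoxybenzaldehyde | COc1cc(C=O)cc(O)c1OC | starting material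
4 | (3-bromobenzylidene)triphenylphosphorane (ylide, not isolated) | Brc1cccc(C=P(c2ccccc2)(c2ccccc2)c2ccccc2)c1 | intermediate
5 | 5-[2-(3-bromophenyl)ethenyl]-2,3-dimethoxyphenol (E/Z mixture, geometry not specified) | COc1cc(C=Cc2cccc(Br)c2)cc(O)c1OC | intermediate
6 | 5-[2-(3-bromophenyl)ethyl]-2,3-dimethoxyphenol | COc1cc(CCc2cccc(Br)c2)cc(O)c1OC | intermediate
7 | acryloyl chloride | C=CC(=O)Cl | starting material
8 | 5-[2-(3-bromophenyl)ethyl]-2,3-dimethoxyphenyl prop-2-enoate | C=CC(=O)Oc1cc(CCc2cccc(Br)c2)cc(OC)c1OC | intermediate
9 | 5-[2-(3-bromophenyl)ethyl]-1-(buta-1,3-dien-2-yloxy)-2,3-dimethoxybenzene | C=CC(=C)Oc1cc(CCc2cccc(Br)c2)cc(OC)c1OC | intermediate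
10 | 3,4-dimethoxy-5-(triisopropylsilyloxy)benzaldehyde | COc1cc(C=O)cc(O[Si](C(C)C)(C(C)C)C(C)C)c1OC | intermediate
11 | [2,3-dimethoxy-5-(2-methoxyethenyl)phenoxy]triisopropylsilane (E/Z mixture, not isolated) | COC=Cc1cc(OC)c(OC)c(O[Si](C(C)C)(C(C)C)C(C)C)c1 | intermediate
12 | 2-[3,4-dimethoxy-5-(triisopropylsilyloxy)phenyl]acetaldehyde | O=CCc1cc(OC)c(OC)c(O[Si](C(C)C)(C(C)C)C(C)C)c1 | intermediate
13 | ethynylmagnesium bromide | C#C[Mg]Br | starting material
14 | 1-[3,4-dimethoxy-5-(triisopropylsilyloxy)phenyl]but-3-yn-2-ol (racemic) | C#CC(O)Cc1cc(OC)c(OC)c(O[Si](C(C)C)(C(C)C)C(C)C)c1 | intermediate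
15 | 1-[3,4-dimethoxy-5-(triisopropylsilyloxy)phenyl]but-3-yn-2-one | C#CC(=O)Cc1cc(OC)c(OC)c(O[Si](C(C)C)(C(C)C)C(C)C)c1 | intermediate
16 | 1-(4-{5-[2-(3-bromophenyl)ethyl]-2,3-dimethoxyphenoxy}cyclohexa-1,4-dien-1-yl)-2-[3,4-dimethoxy-5-(triisopropylsilyloxy)phenyl]ethan-1-one (not isolated) | O=C(Cc1cc(OC)c(OC)c(O[Si](C(C)C)(C(C)C)C(C)C)c1)C1=CCC(Oc2cc(CCc3cccc(Br)c3)cc(OC)c2OC)=CC1 | intermediate
17 | 1-(4-{5-[2-(3-bromophenyl)ethyl]-2,3-dimethoxyphenoxy}phenyl)-2-[3,4-dimethoxy-5-(triisopropylsilyloxy)phenyl]ethan-1-one | COc1cc(CCc2cccc(Br)c2)cc(Oc2ccc(cc2)C(=O)Cc2cc(OC)c(OC)c(O[Si](C(C)C)(C(C)C)C(C)C)c2)c1OC | intermediate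
18 | {5-[2-(4-{5-[2-(3-bromophenyl)ethyl]-2,3-dimethoxyphenoxy}phenyl)ethyl]-2,3-dimethoxyphenoxy}triisopropylsilane | COc1cc(CCc2cccc(Br)c2)cc(Oc2ccc(CCc3cc(OC)c(OC)c(O[Si](C(C)C)(C(C)C)C(C)C)c3)cc2)c1OC | intermediate
19 | 5-[2-(4-{5-[2-(3-bromophenyl)ethyl]-2,3-dimethoxyphenoxy}phenyl)ethyl]-2,3-dimethoxyphenol | COc1cc(CCc2cccc(Br)c2)cc(Oc2ccc(CCc3cc(OC)c(OC)c(O)c3)cc2)c1OC | intermediate
20 | tetra-O-methyl 19-membered macrocycle (ring A–O–ring B–CH2CH2–ring C–O–ring D–CH2CH2–ring A; two methoxy groups on each of rings A and C) | COc1cc2cc(c1OC)Oc1ccc(cc1)CCc1cc(OC)c(OC)c(c1)Oc1cccc(c1)CC2 | intermediate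
21 | CNP0511668.0, the tetraphenol macrocycle (no stereocentre) | Oc1cc2cc(c1O)Oc1ccc(cc1)CCc1cc(O)c(O)c(c1)Oc1cccc(c1)CC2 | target

## Step count and risks

Total: 14 steps. Longest linear sequence: 10 steps (steps 1 to 5, then 10 to 14); the ynone branch (steps 6 to 9) joins at step 10.

**Step 10 (key step).**
- What may go wrong: the aryloxy group is a weaker donor than an alkoxy or silyloxy group, so the cycloaddition may be slow enough for thermal or trace-base-induced isomerisation and oligomerisation of the ynone to compete. Para selectivity may erode. The enol ether of the adduct may hydrolyse before dehydrogenation. DDQ may over-oxidise the CH2 between the ketone and electron-rich ring C.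
- Fallback: sets out from phenol 6 and aldehyde 10 and returns at 18, giving up the cycloaddition and the ynone. Nucleophilic aromatic substitution of 6 on 4-fluorobenzaldehyde (K2CO3, DMF, 120 °C), which ignores the ring D bromide, gives 4-{5-[2-(3-bromophenyl)ethyl]-2,3-dimethoxyphenoxy}benzaldehyde F1. Aldehyde 10 is reduced with NaBH4 to [3,4-dimethoxy-5-(triisopropylsilyloxy)phenyl]methanol F2, converted with CBr4 and PPh3 into the benzyl bromide F3, and quaternised with PPh3 to the phosphonium bromide F4. Wittig olefination of F1 with the ylide from F4 (NaN(SiMe3)2, THF) gives the stilbene F5 as an E/Z mixture, and diimide reduction (TsNHNH2, NaOAc) gives 18.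

**Step 5.**
- What may go wrong: the titanium methylidene may react with the terminal vinyl group instead of the ester carbonyl; the acrylate or the diene may polymerise; the enol ether may hydrolyse during isolation.
- Fallback: sets out from 6 and returns at 9, methylenating a saturated ester and unveiling the vinyl group afterwards. Acylation of 6 with 3-chloropropanoyl chloride and pyridine at low temperature gives the aryl 3-chloropropanoate F6. Methylenation with Cp2Ti(CH2)(Cl)AlMe2 gives 5-[2-(3-bromophenyl)ethyl]-1-[(4-chlorobut-1-en-2-yl)oxy]-2,3-dimethoxybenzene F7. E2 elimination with KOtBu in THF, which removes an allylic hydrogen, gives 9.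

**Step 13.**
- What may go wrong: oligomerisation may outrun closure of the 19-membered ring; the bromide may be lost reductively; the ortho-methoxy phenol may couple slowly with the unactivated bromide.
- Fallback: sets out from 18 and returns at 20, replacing the Ullmann coupling by an oxidative Chan–Lam closure at room temperature. Miyaura borylation of 18 (B2pin2, Pd(dppf)Cl2, KOAc, dioxane, 85 °C) gives the aryl pinacol boronate F8. Bu4NF gives the phenol pinacol boronate F9. NaIO4 with NH4OAc in aqueous acetone gives the phenol boronic acid F10. Cu(OAc)2, pyridine and 4 Å molecular sieves in dilute CH2Cl2 under air then close the diaryl ether to 20.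

**Step 11.**
- What may go wrong: the reduction may stall at a partly reduced stage because the 4-aryloxyphenyl cation is only moderately stabilised; that cation may alkylate an electron-rich ring of another molecule; the silyl ether may be lost early, which is harmless since step 12 removes it anyway.
- Fallback: sets out from 17 and returns at 18 without a free benzylic cation. NaBH4 in MeOH/THF gives the benzylic alcohol F11 (racemic). Dehydration with the Burgess reagent in toluene gives the stilbene F5 already described. Diimide reduction (TsNHNH2, NaOAc) gives 18.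

## Further compounds

F1 | step 10 | 4-{5-[2-(3-bromophenyl)ethyl]-2,3-dimethoxyphenoxy}benzaldehyde | COc1cc(CCc2cccc(Br)c2)cc(Oc2ccc(C=O)cc2)c1OC
F2 | step 10 | [3,4-dimethoxy-5-(triisopropylsilyloxy)phenyl]methanol | COc1cc(CO)cc(O[Si](C(C)C)(C(C)C)C(C)C)c1OC
F3 | step 10 | [5-(bromomethyl)-2,3-dimethoxyphenoxy]triisopropylsilane | COc1cc(CBr)cc(O[Si](C(C)C)(C(C)C)C(C)C)c1OC
F4 | step 10 | [3,4-dimethoxy-5-(triisopropylsilyloxy)benzyl]triphenylphosphonium bromide | COc1cc(C[P+](c2ccccc2)(c2ccccc2)c2ccccc2)cc(O[Si](C(C)C)(C(C)C)C(C)C)c1OC.[Br-]
F5 | step 10 | {5-[2-(4-{5-[2-(3-bromophenyl)ethyl]-2,3-dimethoxyphenoxy}phenyl)ethenyl]-2,3-dimethoxyphenoxy}triisopropylsilane (E/Z mixture, geometry not specified) | COc1cc(CCc2cccc(Br)c2)cc(Oc2ccc(C=Cc3cc(OC)c(OC)c(O[Si](C(C)C)(C(C)C)C(C)C)c3)cc2)c1OC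
F6 | step 5 | 5-[2-(3-bromophenyl)ethyl]-2,3-dimethoxyphenyl 3-chloropropanoate | ClCCC(=O)Oc1cc(CCc2cccc(Br)c2)cc(OC)c1OC
F7 | step 5 | 5-[2-(3-bromophenyl)ethyl]-1-[(4-chlorobut-1-en-2-yl)oxy]-2,3-dimethoxybenzene | ClCCC(=C)Oc1cc(CCc2cccc(Br)c2)cc(OC)c1OC
F8 | step 13 | aryl pinacol boronate of 18 (Bpin in place of Br on ring D, silyl ether retained) | COc1cc(CCc2cccc(c2)B2OC(C)(C)C(C)(C)O2)cc(Oc2ccc(CCc3cc(OC)c(OC)c(O[Si](C(C)C)(C(C)C)C(C)C)c3)cc2)c1OC
F9 | step 13 | phenol pinacol boronate (Bpin on ring D, free phenol on ring C) | COc1cc(CCc2cccc(c2)B2OC(C)(C)C(C)(C)O2)cc(Oc2ccc(CCc3cc(OC)c(OC)c(O)c3)cc2)c1OC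
F10 | step 13 | phenol boronic acid (B(OH)2 on ring D, free phenol on ring C) | COc1cc(CCc2cccc(c2)B(O)O)cc(Oc2ccc(CCc3cc(OC)c(OC)c(O)c3)cc2)c1OC
F11 | step 11 | 1-(4-{5-[2-(3-bromophenyl)ethyl]-2,3-dimethoxyphenoxy}phenyl)-2-[3,4-dimethoxy-5-(triisopropylsilyloxy)phenyl]ethan-1-ol (racemic) | COc1cc(CCc2cccc(Br)c2)cc(Oc2ccc(cc2)C(O)Cc2cc(OC)c(OC)c(O[Si](C(C)C)(C(C)C)C(C)C)c2)c1OC
A1 | alternative 1 | 20-membered macrolactone (ring A aryl ester of the ring B benzoic acid, tetra-O-methyl) | COc1cc2cc(c1OC)OC(=O)c1ccc(cc1)CCc1cc(OC)c(OC)c(c1)Oc1cccc(c1)CC2
A2 | alternative 1 | tetra-O-methyl 19-membered macrocycle (same structure as 20) | COc1cc2cc(c1OC)Oc1ccc(cc1)CCc1cc(OC)c(OC)c(c1)Oc1cccc(c1)CC2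
A3 | alternative 2 | 4-hydroxy-6-methyl-2H-pyran-2-one (triacetic acid lactone) | Cc1cc(O)cc(=O)o1
A4 | alternative 2 | methyl 3-[(6-{2-[3-(4-bromophenoxy)-4,5-dimethoxyphenyl]ethyl}-2-oxo-2H-pyran-4-yl)oxy]-4,5-dimethoxybenzoate | COC(=O)c1cc(OC)c(OC)c(Oc2cc(CCc3cc(OC)c(OC)c(Oc4ccc(Br)cc4)c3)oc(=O)c2)c1
A5 | alternative 2 | phenyl vinyl sulfoxide | C=CS(=O)c1ccccc1
A6 | alternative 2 | methyl 3-(3-{2-[3-(4-bromophenoxy)-4,5-dimethoxyphenyl]ethyl}phenoxy)-4,5-dimethoxybenzoate | COC(=O)c1cc(OC)c(OC)c(Oc2cccc(CCc3cc(OC)c(OC)c(Oc4ccc(Br)cc4)c3)c2)c1
A7 | alternative 3 | 5-(3-bromophenyl)-1-diazo-3-methylidenepentan-2-one | C=C(CCc1cccc(Br)c1)C(=O)C=[N+]=[N-]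
A8 | alternative 3 | di-tert-butoxyethyne | CC(C)(C)OC#COC(C)(C)C
A9 | alternative 3 | 5-[2-(3-bromophenyl)ethyl]-2,3-di-tert-butoxyphenol | CC(C)(C)Oc1cc(CCc2cccc(Br)c2)cc(O)c1OC(C)(C)C
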